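**Strategy.** Ring B is taken apart at C1'–C2', C3'–C4' and C4'–C5'. This leads back to a cyclobut-2-enone carried through its C2 on C3 of the finished chromanone (rings A and C) and to a prenylated methoxyalkyne. In one thermal operation the derived vinylketene takes up the alkyne and closes to the arene. C1' (bonded to C3), the C2' methoxy, the C3' prenyl and the C4' hydroxyl thereby arise on four adjacent carbons, while C5' and C6' stay unsubstituted. The precursor is the (3S)-3,5-bis(silyl ether) of the 7-methoxy-8-prenyl-3-hydroxychromanone with the four-membered enone on C3; its stereocentre comes from a carbene-catalysed benzoin closure.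

Key step: step 12

Assumption: the (5aS,10bR) antipode of the triazolium precatalyst is taken to give the (3S) benzoin adduct; if correlation shows the opposite sense, the (5aR,10bS) antipode is used.
Remark: both hydroxyls that must be masked during the ketene chemistry are carried as silyl ethers, so the last step needs only buffered fluoride and no acid (acid would threaten the ortho-prenyl phenol and the tertiary benzylic carbinol).
Remark: enol ether 14 and adduct 15 are isomer mixtures at centres that are removed in step 9; only C3 matters.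

**Step 1**
Reactants: 1 2-hydroxy-4,6-dimethoxybenzaldehyde
Product: 2 2,6-dihydroxy-4-methoxybenzaldehyde
Conditions: AlCl3 (3 equiv), CH2Cl2, 0 °C → reflux; aq. HCl
Reagents that add atoms: none
Why: Chelation-controlled ether cleavage (Lewis-acid demethylation ortho to a carbonyl): aluminium bound to the formyl oxygen cleaves the ortho methyl ether, while the para methoxy group lacks this activation and should stay.

**Step 2**
Reactants: 2 2,6-dihydroxy-4-methoxybenzaldehyde; 3 prenyl bromide (1-bromo-3-methylbut-2-ene)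
Product: 4 2-hydroxy-4-methoxy-6-(3-methylbut-2-enyloxy)benzaldehyde
Conditions: K2CO3 (1.1 equiv), acetone, rt
Reagents that add atoms: none
Why: Williamson O-alkylation of a symmetrical diol; after the first alkylation the remaining hydroxyl is hydrogen-bonded to the aldehyde, which should stop the reaction at the mono-ether.

**Step 3**
Reactants: 5 4,4-dimethoxybutan-2-one
Product: 7 1-bromo-4,4-dimethoxybutan-2-one, via silyl enol ether 6 (not isolated)
Conditions: LiN(i-Pr)2, THF, −78 °C; Me3SiCl; then NBS, −78 → 0 °C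
Reagents that add atoms: N-bromosuccinimide, O=C1CCC(=O)N1Br
Why: Regioselective α-bromination through a kinetic silyl enol ether: the methyl group is deprotonated in preference to the hindered methylene, and the acetal never meets acid.

**Step 4**
Reactants: 4 2-hydroxy-4-methoxy-6-(3-methylbut-2-enyloxy)benzaldehyde; 7 1-bromo-4,4-dimethoxybutan-2-one
Product: 8 2-(4,4-dimethoxy-2-oxobutoxy)-4-methoxy-6-(3-methylbut-2-enyloxy)benzaldehyde
Conditions: K2CO3, DMF, rt
Reagents that add atoms: none
Why: Williamson alkylation of the chelated phenol with a reactive α-bromo ketone at room temperature, mild enough to avoid aldol closure of the keto aldehyde to a benzofuran.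

**Step 5**
Reactants: 8 2-(4,4-dimethoxy-2-oxobutoxy)-4-methoxy-6-(3-methylbut-2-enyloxy)benzaldehyde
Product: 9 (3S)-3-(2,2-dimethoxyethyl)-3-hydroxy-7-methoxy-5-(3-methylbut-2-enyloxy)chroman-4-one
Conditions: (5aS,10bR)-2-(pentafluorophenyl)-5a,10b-dihydro-4H,6H-indeno[2,1-b][1,2,4]triazolo[4,3-d][1,4]oxazin-2-ium tetrafluoroborate (10 mol%), Et3N (20 mol%), toluene, rt
Reagents that add atoms: none
Why: Carbene-catalysed intramolecular crossed benzoin reaction, established for 2-(2-oxoalkoxy)benzaldehydes: the aldehyde becomes an acyl anion equivalent that attacks the ketone through a six-membered transition state and closes ring C; the C3 stereocentre is set by the chiral triazolylidene (face selection at the ketone), and the weak base should spare the β-keto acetal.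

**Step 6**
Reactants: 9 (3S)-3-(2,2-dimethoxyethyl)-3-hydroxy-7-methoxy-5-(3-methylbut-2-enyloxy)chroman-4-one
Product: 12 (3S)-3-(2,2-dimethoxyethyl)-3,5-dihydroxy-7-methoxy-8-(3-methylbut-2-enyl)chroman-4-one, via ortho-dienone 10 (not isolated), via para-dienone 11 (not isolated)
Conditions: Eu(fod)3 [tris(6,6,7,7,8,8,8-heptafluoro-2,2-dimethyloctane-3,5-dionato)europium] (10 mol%), NaHCO3, PhCl, 85 °C
Reagents that add atoms: none
Why: Lewis-acid-catalysed para-Claisen (Claisen–Cope) rearrangement, known for 5-prenyloxy chromanones and chromones: [3,3] shift to C6, Cope shift to C8 and enolisation should place the normal prenyl group para to O5 (between O1 and the methoxy group) and free the chelated 5-hydroxyl; C3 is not involved.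

**Step 7**
Reactants: 12 (3S)-3-(2,2-dimethoxyethyl)-3,5-dihydroxy-7-methoxy-8-(3-methylbut-2-enyl)chroman-4-one
Product: 14 (3S)-3,5-bis(tert-butyldimethylsilyloxy)-7-methoxy-3-(2-methoxyethenyl)-8-(3-methylbut-2-enyl)chroman-4-one (E/Z mixture), via bis-silyl acetal 13 (not isolated)
Conditions: t-BuMe2SiOTf (2.5 equiv), i-Pr2NEt (6 equiv), CH2Cl2, −78 → 0 °C; then Me3SiOTf (1.3 equiv), 0 °C → rt
Reagents that add atoms: tert-butyldimethylsilyl trifluoromethanesulfonate, CC(C)(C)[Si](C)(C)OS(=O)(=O)C(F)(F)F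
Why: Silyl triflate O-silylation of the phenol and the tertiary alcohol, then the silyl triflate/amine conversion of a dimethyl acetal into its methyl enol ether (oxocarbenium formation and deprotonation); both alkene isomers serve in step 8.

**Step 8**
Reactants: 14 (3S)-3,5-bis(tert-butyldimethylsilyloxy)-7-methoxy-3-(2-methoxyethenyl)-8-(3-methylbut-2-enyl)chroman-4-one
Product: 15 (3S)-3,5-bis(tert-butyldimethylsilyloxy)-3-(3,3-dichloro-2-methoxy-4-oxocyclobutyl)-7-methoxy-8-(3-methylbut-2-enyl)chroman-4-one (diastereomer mixture at the two cyclobutane CH carbons)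
Conditions: Cl2CHCOCl (1.5 equiv), Et3N (1.4 equiv, slow addition), Et2O, 0 °C → rt
Reagents that add atoms: dichloroacetyl chloride, O=C(Cl)C(Cl)Cl
Why: Ketene–enol ether [2+2] cycloaddition: the ketene carbonyl carbon bonds to the nucleophilic β-carbon of the enol ether (the carbon on C3), so the chromanone sits α to the new carbonyl and CCl2 next to the methoxy carbon; amine-generated dichloroketene should add to the enol ether far faster than to the prenyl alkenes, and the two new ring stereocentres are uncontrolled and both vanish in step 9.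

**Step 9**
Reactants: 15 (3S)-3,5-bis(tert-butyldimethylsilyloxy)-3-(3,3-dichloro-2-methoxy-4-oxocyclobutyl)-7-methoxy-8-(3-methylbut-2-enyl)chroman-4-one
Product: 17 (3S)-3,5-bis(tert-butyldimethylsilyloxy)-3-(3,3-dichloro-4-oxocyclobut-1-enyl)-7-methoxy-8-(3-methylbut-2-enyl)chroman-4-one, via trimethylsilyl enol ether 16 (not isolated)
Conditions: LiN(SiMe3)2, Me3SiCl (internal quench), THF, −78 °C; then CH2Cl2, Me3SiOTf (10 mol%), −78 → 0 °C
Reagents that add atoms: none
Why: Proposed new method: the CCl2 carbon has no hydrogen, so enolisation can only go toward the carbon that carries the chromanone, and internal silylation fixes this enol as 16; catalytic Me3SiOTf should then ionise the allylic methoxy group as Me3SiOMe to an O-silylated cyclobutenone cation that collapses to 17, which puts the double bond between the substituted α-carbon and the former methoxy carbon by construction; the closest known reaction type is the Lewis-acid elimination of β-alkoxy silyl enol ethers to enones, and amine bases are avoided because with them loss of HCl toward a 2-chloro-3-methoxy enone is the expected course.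

**Step 10**
Reactants: 17 (3S)-3,5-bis(tert-butyldimethylsilyloxy)-3-(3,3-dichloro-4-oxocyclobut-1-enyl)-7-methoxy-8-(3-methylbut-2-enyl)chroman-4-one
Product: 18 (3S)-3,5-bis(tert-butyldimethylsilyloxy)-7-methoxy-8-(3-methylbut-2-enyl)-3-(4-oxocyclobut-1-enyl)chroman-4-one
Conditions: Zn dust, AcOH, TMEDA, EtOH, 0 °C
Reagents that add atoms: none
Why: Reductive dechlorination of a 4,4-dichlorocyclobutenone with zinc in buffered acetic acid, the usual finish of dichloroketene-based cyclobutenone syntheses; silyl ethers, prenyl groups and the aryl ketone should be inert.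

**Step 11**
Reactants: 19 2-chloro-1,1-dimethoxyethane; 3 prenyl bromide (1-bromo-3-methylbut-2-ene)
Product: 21 1-methoxy-5-methylhex-4-en-1-yne, via lithium methoxyacetylide 20 (not isolated)
Conditions: LiN(i-Pr)2 (3.0 equiv), THF, −78 → 0 °C; then CuBr·SMe2 (5 mol%), 3, −30 °C → rt
Reagents that add atoms: none
Why: Twofold elimination and deprotonation of the chloroacetal give the methoxyacetylide, which is alkylated at the primary carbon of the allylic bromide under copper catalysis (alkynylation of an allylic halide); no strong base is left to isomerise the skipped enyne.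

**Step 12**
Reactants: 18 (3S)-3,5-bis(tert-butyldimethylsilyloxy)-7-methoxy-8-(3-methylbut-2-enyl)-3-(4-oxocyclobut-1-enyl)chroman-4-one; 21 1-methoxy-5-methylhex-4-en-1-yne
Product: 26 (3S)-3,5-bis(tert-butyldimethylsilyloxy)-3-[4-hydroxy-2-methoxy-3-(3-methylbut-2-enyl)phenyl]-7-methoxy-8-(3-methylbut-2-enyl)chroman-4-one, via vinylketene 22 (not isolated), via 4-vinylcyclobutenone 23 (not isolated), via dienylketene 24 (not isolated), via cyclohexadienone 25 (not isolated)
Conditions: 21 (2.5 equiv), toluene (0.1 M), 80 °C then 110 °C, sealed tube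
Reagents that add atoms: none
Why: Danheiser benzannulation: thermal 4π electrocyclic opening of 18 gives vinylketene 22, whose ketene carbon (future C4') adds to the nucleophilic prenyl-bearing carbon of the ynol ether while its α-carbon (C1') bonds to the methoxy-bearing carbon, giving 4-vinylcyclobutenone 23. Reversible 4π opening of 23 to dienylketene 24 is followed by 6π electrocyclisation (C4'–C5') to cyclohexadienone 25, which tautomerises to phenol 26. The closest known reaction type is the thermal benzannulation of cyclobutenones with 1-alkoxyalkynes. Ring B is closed by a 6π disrotatory electrocyclisation of a dienylketene; no stereocentre is formed, and the quaternary C3, which has no hydrogen, should pass unchanged. The step needs the regioselectivity of the ketene–alkyne [2+2], which the polarisation of the methoxyalkyne secures, so that the prenyl group falls between the C4' hydroxyl and the C2' methoxy group. Excess alkyne should limit acylation of the product phenol by 22.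

**Step 13**
Reactants: 26 (3S)-3,5-bis(tert-butyldimethylsilyloxy)-3-[4-hydroxy-2-methoxy-3-(3-methylbut-2-enyl)phenyl]-7-methoxy-8-(3-methylbut-2-enyl)chroman-4-one
Product: 27 sophonorol F [(3S)-3,5-dihydroxy-3-[4-hydroxy-2-methoxy-3-(3-methylbut-2-enyl)phenyl]-7-methoxy-8-(3-methylbut-2-enyl)chroman-4-one]
Conditions: Bu4NF, AcOH (1:1), THF, 0 °C → rt
Reagents that add atoms: none
Why: Fluoride desilylation of the aryl and the tertiary silyl ether under buffered, non-acidic conditions, so that neither the ortho-prenyl phenol (chroman formation) nor the tertiary benzylic carbinol (dehydration) meets acid; the stereocentre is untouched.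

**Compound list**

1 | 2-hydroxy-4,6-dimethoxybenzaldehyde | COc1cc(O)c(C=O)c(OC)c1 | starting material
2 | 2,6-dihydroxy-4-methoxybenzaldehyde | COc1cc(O)c(C=O)c(O)c1 | intermediate
3 | prenyl bromide (1-bromo-3-methylbut-2-ene) | CC(C)=CCBr | starting material
4 | 2-hydroxy-4-methoxy-6-(3-methylbut-2-enyloxy)benzaldehyde | COc1cc(O)c(C=O)c(OCC=C(C)C)c1 | intermediate
5 | 4,4-dimethoxybutan-2-one | CC(=O)CC(OC)OC | starting material
6 | 4,4-dimethoxy-2-(trimethylsilyloxy)but-1-ene | C=C(O[Si](C)(C)C)CC(OC)OC | intermediate (not isolated)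
7 | 1-bromo-4,4-dimethoxybutan-2-one | BrCC(=O)CC(OC)OC | intermediate
8 | 2-(4,4-dimethoxy-2-oxobutoxy)-4-methoxy-6-(3-methylbut-2-enyloxy)benzaldehyde | COc1cc(OCC(=O)CC(OC)OC)c(C=O)c(OCC=C(C)C)c1 | intermediate
9 | (3S)-3-(2,2-dimethoxyethyl)-3-hydroxy-7-methoxy-5-(3-methylbut-2-enyloxy)chroman-4-one | COc1cc(OCC=C(C)C)c2c(c1)OC[C@@](O)(CC(OC)OC)C2=O | intermediate
10 | (3S)-3-(2,2-dimethoxyethyl)-3-hydroxy-7-methoxy-6-(2-methylbut-3-en-2-yl)-2,3-dihydrochromene-4,5(6H)-dione (ortho-dienone, C6 epimers) | COC=1C(C(C)(C)C=C)C(=O)C2=C(C=1)OC[C@@](O)(CC(OC)OC)C2=O | intermediate (not isolated)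
11 | (3S)-3-(2,2-dimethoxyethyl)-3-hydroxy-7-methoxy-8-(3-methylbut-2-enyl)-2,3-dihydrochromene-4,5(8H)-dione (para-dienone, C8 epimers) | COC1=CC(=O)C2=C(C1CC=C(C)C)OC[C@@](O)(CC(OC)OC)C2=O | intermediate (not isolated)
12 | (3S)-3-(2,2-dimethoxyethyl)-3,5-dihydroxy-7-methoxy-8-(3-methylbut-2-enyl)chroman-4-one | COc1cc(O)c2c(c1CC=C(C)C)OC[C@@](O)(CC(OC)OC)C2=O | intermediate
13 | (3S)-3,5-bis(tert-butyldimethylsilyloxy)-3-(2,2-dimethoxyethyl)-7-methoxy-8-(3-methylbut-2-enyl)chroman-4-one | COc1cc(O[Si](C)(C)C(C)(C)C)c2c(c1CC=C(C)C)OC[C@@](O[Si](C)(C)C(C)(C)C)(CC(OC)OC)C2=O | intermediate (not isolated)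
14 | (3S)-3,5-bis(tert-butyldimethylsilyloxy)-7-methoxy-3-(2-methoxyethenyl)-8-(3-methylbut-2-enyl)chroman-4-one (E/Z mixture) | COc1cc(O[Si](C)(C)C(C)(C)C)c2c(c1CC=C(C)C)OC[C@@](O[Si](C)(C)C(C)(C)C)(C=COC)C2=O | intermediate
15 | (3S)-3,5-bis(tert-butyldimethylsilyloxy)-3-(3,3-dichloro-2-methoxy-4-oxocyclobutyl)-7-methoxy-8-(3-methylbut-2-enyl)chroman-4-one (diastereomer mixture in the four-membered ring) | COc1cc(O[Si](C)(C)C(C)(C)C)c2c(c1CC=C(C)C)OC[C@@](O[Si](C)(C)C(C)(C)C)(C1C(=O)C(Cl)(Cl)C1OC)C2=O | intermediate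
16 | (3S)-3,5-bis(tert-butyldimethylsilyloxy)-3-[3,3-dichloro-4-methoxy-2-(trimethylsilyloxy)cyclobut-1-enyl]-7-methoxy-8-(3-methylbut-2-enyl)chroman-4-one (epimers at the methoxy carbon) | COc1cc(O[Si](C)(C)C(C)(C)C)c2c(c1CC=C(C)C)OC[C@@](O[Si](C)(C)C(C)(C)C)(C1=C(O[Si](C)(C)C)C(Cl)(Cl)C1OC)C2=O | intermediate (not isolated)
17 | (3S)-3,5-bis(tert-butyldimethylsilyloxy)-3-(3,3-dichloro-4-oxocyclobut-1-enyl)-7-methoxy-8-(3-methylbut-2-enyl)chroman-4-one | COc1cc(O[Si](C)(C)C(C)(C)C)c2c(c1CC=C(C)C)OC[C@@](O[Si](C)(C)C(C)(C)C)(C1=CC(Cl)(Cl)C1=O)C2=O | intermediate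
18 | (3S)-3,5-bis(tert-butyldimethylsilyloxy)-7-methoxy-8-(3-methylbut-2-enyl)-3-(4-oxocyclobut-1-enyl)chroman-4-one (key-step precursor) | COc1cc(O[Si](C)(C)C(C)(C)C)c2c(c1CC=C(C)C)OC[C@@](O[Si](C)(C)C(C)(C)C)(C1=CCC1=O)C2=O | intermediate
19 | 2-chloro-1,1-dimethoxyethane | COC(CCl)OC | starting material
20 | lithium methoxyacetylide | [Li]C#COC | intermediate (not isolated)
21 | 1-methoxy-5-methylhex-4-en-1-yne | COC#CCC=C(C)C | intermediate
22 | (3S)-3,5-bis(tert-butyldimethylsilyloxy)-7-methoxy-8-(3-methylbut-2-enyl)-3-(1-oxobuta-1,3-dien-2-yl)chroman-4-one (vinylketene) | COc1cc(O[Si](C)(C)C(C)(C)C)c2c(c1CC=C(C)C)OC[C@@](O[Si](C)(C)C(C)(C)C)(C(=C=O)C=C)C2=O | intermediate (not isolated)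
23 | (3S)-3,5-bis(tert-butyldimethylsilyloxy)-3-[1-ethenyl-2-methoxy-3-(3-methylbut-2-enyl)-4-oxocyclobut-2-enyl]-7-methoxy-8-(3-methylbut-2-enyl)chroman-4-one (epimers at the ring carbon on C3) | COc1cc(O[Si](C)(C)C(C)(C)C)c2c(c1CC=C(C)C)OC[C@@](O[Si](C)(C)C(C)(C)C)(C1(C=C)C(OC)=C(CC=C(C)C)C1=O)C2=O | intermediate (not isolated)
24 | (3S)-3,5-bis(tert-butyldimethylsilyloxy)-7-methoxy-3-[3-methoxy-2-(3-methylbut-2-enyl)-1-oxohexa-1,3,5-trien-4-yl]-8-(3-methylbut-2-enyl)chroman-4-one (dienylketene) | COc1cc(O[Si](C)(C)C(C)(C)C)c2c(c1CC=C(C)C)OC[C@@](O[Si](C)(C)C(C)(C)C)(C(C=C)=C(OC)C(CC=C(C)C)=C=O)C2=O | intermediate (not isolated)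
25 | (3S)-3,5-bis(tert-butyldimethylsilyloxy)-7-methoxy-3-[6-methoxy-5-(3-methylbut-2-enyl)-4-oxocyclohexa-1,5-dienyl]-8-(3-methylbut-2-enyl)chroman-4-one | COc1cc(O[Si](C)(C)C(C)(C)C)c2c(c1CC=C(C)C)OC[C@@](O[Si](C)(C)C(C)(C)C)(C1=CCC(=O)C(CC=C(C)C)=C1OC)C2=O | intermediate (not isolated)
26 | (3S)-3,5-bis(tert-butyldimethylsilyloxy)-3-[4-hydroxy-2-methoxy-3-(3-methylbut-2-enyl)phenyl]-7-methoxy-8-(3-methylbut-2-enyl)chroman-4-one (sophonorol F 3,5-bis-silyl ether) | COc1cc(O[Si](C)(C)C(C)(C)C)c2c(c1CC=C(C)C)OC[C@@](O[Si](C)(C)C(C)(C)C)(c1ccc(O)c(CC=C(C)C)c1OC)C2=O | intermediate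
27 | sophonorol F, (3S)-3,5-dihydroxy-3-[4-hydroxy-2-methoxy-3-(3-methylbut-2-enyl)phenyl]-7-methoxy-8-(3-methylbut-2-enyl)chroman-4-one | COc1cc(O)c2c(c1CC=C(C)C)OC[C@@](O)(c1ccc(O)c(CC=C(C)C)c1OC)C2=O | target

**Step count.** Total: 13 steps. Longest linear sequence: 11 steps (1, 2, 4, 5, 6, 7, 8, 9, 10, 12, 13) from compound 1; steps 3 and 11 are one-step branches.

**Steps most likely to fail**

1. Step 9 (proposed new method). Ionisation of the methoxy group may be slow because the two chlorines destabilise the cation. The enolate or the enol silane may instead lose chloride (cine-type rearrangement), or the strained ring may open. The fallback sets out from 15 and rejoins the route at 18. Compound 15 is first dechlorinated with Zn, AcOH and TMEDA in EtOH at 0 °C, the known reduction of dichloroketene–enol ether adducts, to (3S)-3,5-bis(tert-butyldimethylsilyloxy)-7-methoxy-3-(2-methoxy-4-oxocyclobutyl)-8-(3-methylbut-2-enyl)chroman-4-one F1. Methanol is then eliminated from F1 under acid catalysis (TsOH cat., 4 Å molecular sieves, CH2Cl2), the classical passage from 3-alkoxycyclobutanones to cyclobutenones, to give 18. Regiocontrol then rests on the preference for the more substituted enol and not on a blocked position, so the 4-substituted isomer would have to be separated.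

2. Step 12 (key step). The 4π opening of the crowded cyclobutenone may need temperatures at which the ketene is lost to dimerisation or to acylation of the product phenol, and capture of the ketene at its fully substituted α-carbon may be slow. The fallback generates the same vinylketene photochemically at room temperature from a diazo enone (Wolff rearrangement with vinyl migration, the diazo-ketone variant of the benzannulation). It sets out from 14 and rejoins the route at 22, and so at 26.
   - Mild hydrolysis of the enol ether (PPTS, acetone–H2O) should give [(3S)-3,5-bis(tert-butyldimethylsilyloxy)-7-methoxy-8-(3-methylbut-2-enyl)-4-oxochroman-3-yl]acetaldehyde F2.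
   - CH2=CHMgBr (THF, −78 °C) adds to the aldehyde to give the allylic alcohol (3S)-3,5-bis(tert-butyldimethylsilyloxy)-3-(2-hydroxybut-3-enyl)-7-methoxy-8-(3-methylbut-2-enyl)chroman-4-one F3.
   - Dess–Martin periodinane oxidises it to the vinyl ketone (3S)-3,5-bis(tert-butyldimethylsilyloxy)-7-methoxy-8-(3-methylbut-2-enyl)-3-(2-oxobut-3-enyl)chroman-4-one F4.
   - Detrifluoroacetylative diazo transfer (LiN(SiMe3)2, then CF3CO2CH2CF3, THF, −78 °C) passes through the unisolated trifluoroacetyl ketone (3S)-3,5-bis(tert-butyldimethylsilyloxy)-7-methoxy-8-(3-methylbut-2-enyl)-3-(1,1,1-trifluoro-2,4-dioxohex-5-en-3-yl)chroman-4-one F5.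
   - MsN3, Et3N and H2O in MeCN then give the diazo enone (3S)-3,5-bis(tert-butyldimethylsilyloxy)-3-(1-diazo-2-oxobut-3-enyl)-7-methoxy-8-(3-methylbut-2-enyl)chroman-4-one F6.
   - Irradiation of F6 with 21 in CH2Cl2 (Pyrex filter, rt) should give 22; brief heating at 80 °C then completes the passage through 23, 24 and 25 to 26.

3. Step 6. Para-selectivity may be poor: ortho-dienone 10 may enolise to the 6-(1,1-dimethylallyl) phenol faster than it undergoes the Cope shift to C8. The fallback installs the prenyl group regiospecifically before ring C is built, by ortho-Claisen rearrangement of a 1,1-dimethylallyl ether. It sets out from 2 and rejoins the route at 13.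
   - Mono-O-alkylation of 2 with 3-chloro-3-methylbut-1-yne (CuCl2 cat., DBU, MeCN, 0 °C) gives 2-hydroxy-4-methoxy-6-(2-methylbut-3-yn-2-yloxy)benzaldehyde F7.
   - t-BuMe2SiCl and imidazole in DMF give 2-(tert-butyldimethylsilyloxy)-4-methoxy-6-(2-methylbut-3-yn-2-yloxy)benzaldehyde F8.
   - Semihydrogenation (H2, Pb-poisoned Pd/CaCO3, quinoline) gives 2-(tert-butyldimethylsilyloxy)-4-methoxy-6-(2-methylbut-3-en-2-yloxy)benzaldehyde F9.
   - Heating in toluene at 110 °C should give 6-(tert-butyldimethylsilyloxy)-2-hydroxy-4-methoxy-3-(3-methylbut-2-enyl)benzaldehyde F10, because the only free ortho position lies between the oxygen and the methoxy group.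
   - Alkylation with 7 (K2CO3, DMF, rt) gives 6-(tert-butyldimethylsilyloxy)-2-(4,4-dimethoxy-2-oxobutoxy)-4-methoxy-3-(3-methylbut-2-enyl)benzaldehyde F11.
   - Benzoin closure under the conditions of step 5 gives (3S)-5-(tert-butyldimethylsilyloxy)-3-(2,2-dimethoxyethyl)-3-hydroxy-7-methoxy-8-(3-methylbut-2-enyl)chroman-4-one F12.
   - Silylation of the tertiary alcohol (t-BuMe2SiOTf, i-Pr2NEt, CH2Cl2) gives 13, which is carried on in the same flask as in step 7.

**Further compounds**

F1 | step 9 | (3S)-3,5-bis(tert-butyldimethylsilyloxy)-7-methoxy-3-(2-methoxy-4-oxocyclobutyl)-8-(3-methylbut-2-enyl)chroman-4-one | COc1cc(O[Si](C)(C)C(C)(C)C)c2c(c1CC=C(C)C)OC[C@@](O[Si](C)(C)C(C)(C)C)(C1C(=O)CC1OC)C2=O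
F2 | step 12 | [(3S)-3,5-bis(tert-butyldimethylsilyloxy)-7-methoxy-8-(3-methylbut-2-enyl)-4-oxochroman-3-yl]acetaldehyde | COc1cc(O[Si](C)(C)C(C)(C)C)c2c(c1CC=C(C)C)OC[C@@](O[Si](C)(C)C(C)(C)C)(CC=O)C2=O
F3 | step 12 | (3S)-3,5-bis(tert-butyldimethylsilyloxy)-3-(2-hydroxybut-3-enyl)-7-methoxy-8-(3-methylbut-2-enyl)chroman-4-one (carbinol epimers) | COc1cc(O[Si](C)(C)C(C)(C)C)c2c(c1CC=C(C)C)OC[C@@](O[Si](C)(C)C(C)(C)C)(CC(O)C=C)C2=O
F4 | step 12 | (3S)-3,5-bis(tert-butyldimethylsilyloxy)-7-methoxy-8-(3-methylbut-2-enyl)-3-(2-oxobut-3-enyl)chroman-4-one | COc1cc(O[Si](C)(C)C(C)(C)C)c2c(c1CC=C(C)C)OC[C@@](O[Si](C)(C)C(C)(C)C)(CC(=O)C=C)C2=O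
F5 | step 12 | (3S)-3,5-bis(tert-butyldimethylsilyloxy)-7-methoxy-8-(3-methylbut-2-enyl)-3-(1,1,1-trifluoro-2,4-dioxohex-5-en-3-yl)chroman-4-one | COc1cc(O[Si](C)(C)C(C)(C)C)c2c(c1CC=C(C)C)OC[C@@](O[Si](C)(C)C(C)(C)C)(C(C(=O)C(F)(F)F)C(=O)C=C)C2=O
F6 | step 12 | (3S)-3,5-bis(tert-butyldimethylsilyloxy)-3-(1-diazo-2-oxobut-3-enyl)-7-methoxy-8-(3-methylbut-2-enyl)chroman-4-one | COc1cc(O[Si](C)(C)C(C)(C)C)c2c(c1CC=C(C)C)OC[C@@](O[Si](C)(C)C(C)(C)C)(C(=[N+]=[N-])C(=O)C=C)C2=O
F7 | step 6 | 2-hydroxy-4-methoxy-6-(2-methylbut-3-yn-2-yloxy)benzaldehyde | COc1cc(O)c(C=O)c(OC(C)(C)C#C)c1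
F8 | step 6 | 2-(tert-butyldimethylsilyloxy)-4-methoxy-6-(2-methylbut-3-yn-2-yloxy)benzaldehyde | COc1cc(O[Si](C)(C)C(C)(C)C)c(C=O)c(OC(C)(C)C#C)c1
F9 | step 6 | 2-(tert-butyldimethylsilyloxy)-4-methoxy-6-(2-methylbut-3-en-2-yloxy)benzaldehyde | COc1cc(O[Si](C)(C)C(C)(C)C)c(C=O)c(OC(C)(C)C=C)c1
F10 | step 6 | 6-(tert-butyldimethylsilyloxy)-2-hydroxy-4-methoxy-3-(3-methylbut-2-enyl)benzaldehyde | COc1cc(O[Si](C)(C)C(C)(C)C)c(C=O)c(O)c1CC=C(C)C
F11 | step 6 | 6-(tert-butyldimethylsilyloxy)-2-(4,4-dimethoxy-2-oxobutoxy)-4-methoxy-3-(3-methylbut-2-enyl)benzaldehyde | COc1cc(O[Si](C)(C)C(C)(C)C)c(C=O)c(OCC(=O)CC(OC)OC)c1CC=C(C)C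
F12 | step 6 | (3S)-5-(tert-butyldimethylsilyloxy)-3-(2,2-dimethoxyethyl)-3-hydroxy-7-methoxy-8-(3-methylbut-2-enyl)chroman-4-one | COc1cc(O[Si](C)(C)C(C)(C)C)c2c(c1CC=C(C)C)OC[C@@](O)(CC(OC)OC)C2=O
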